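**Retrosynthetic overview**

1. Numbering used throughout: seven-membered ring C1(O-veratroyl)–C2–C3(CH3)=C4–C5(=O)–C6(CH3)–C10(H); five-membered ring C6–C7–C8–C9(OH, iPr)–C10.
2. The enone comes from its β,γ-isomer; the seven-membered ring is closed last at C4–C5 by a carbonyl-ene reaction of a C5 aldehyde with a methallyl group that was added to a C1 aldehyde (C1–C2), and the C1 oxygen is then veratroylated.
3. C9–OH and C10–H come from reductive opening of an α,β-epoxy aldehyde, hence from a cyclopentene carbaldehyde with C9=C10.
4. Feature on which the plan rests: the cyclopentane C6–C7–C8–C9–C10, with quaternary C6 (CH3, C5), C9 (iPr) and C1 on C10, is a contracted cyclohexene. Cutting C1=C9 of a 4-isopropyl-1-methylcyclohex-3-ene (C5 masked as dimethyl acetal) and bonding C10 to C9 gives it.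
5. That cyclohexene is the para Diels–Alder adduct of 2-isopropylbuta-1,3-diene and methacrolein, which sets C6. Ring order: six-membered carbocycle (sacrificed), then five-membered ring, then seven-membered ring.

Key step: step 5

Assumption: the oxazaborolidinium catalyst from (S)-α,α-diphenylprolinol is taken to give the (S)-aldehyde 5; should its facial sense be the reverse, the catalyst from (R)-α,α-diphenylprolinol is used and nothing else changes.

**Route**

Step 1
Reactants: 1 3-methylbutanal
Product: 2 3-methyl-2-methylidenebutanal (2-isopropylacrolein)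
Conditions: 37% aq. HCHO, pyrrolidine (10 mol%), propionic acid (10 mol%), iPrOH, 45 °C
Reagents that add atoms: formaldehyde, C=O
Why: Amine-catalysed Mannich-type α-methylenation of an aldehyde, in which the enamine of 1 adds to the formaldehyde-derived iminium ion and loss of the amine from the Mannich base leaves the 2-substituted acrolein, with no stereocentre formed.

Step 2
Reactants: 2 3-methyl-2-methylidenebutanal
Product: 3 2-isopropylbuta-1,3-diene
Conditions: Ph3PCH3Br, KOtBu, Et2O, 0 °C → rt; fractional distillation
Reagents that add atoms: methyltriphenylphosphonium bromide, C[P+](c1ccccc1)(c1ccccc1)c1ccccc1.[Br-]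
Why: Wittig methylenation by the non-stabilised ylide made in the flask, which attacks the carbonyl group of the enal in 1,2-fashion and should give the volatile 2-substituted diene, with no stereocentre formed.

Step 3
Reactants: 3 2-isopropylbuta-1,3-diene; 4 methacrolein
Product: 5 (1S)-1-methyl-4-(propan-2-yl)cyclohex-3-ene-1-carbaldehyde
Conditions: B-(o-tolyl) oxazaborolidine from (S)-α,α-diphenylprolinol (10 mol%), Tf2NH (10 mol%), CH2Cl2, −78 °C
Reagents that add atoms: none
Why: Enantioselective Diels–Alder reaction catalysed by a chiral oxazaborolidinium ion, in which the 2-substituted diene gives the para (1,4) adduct because its larger terminal HOMO coefficient meets the β-carbon of the boron-bound enal, and the catalyst, holding the s-trans enal by B–O coordination and a formyl C–H···O contact while an aryl group screens one face, sets the only stereocentre, quaternary C6, as (S).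

Step 4
Reactants: 5 (1S)-1-methyl-4-(propan-2-yl)cyclohex-3-ene-1-carbaldehyde
Product: 6 (4S)-4-(dimethoxymethyl)-4-methyl-1-(propan-2-yl)cyclohex-1-ene
Conditions: HC(OMe)3, MeOH, p-TsOH·H2O (2 mol%), rt; NaHCO3 quench
Reagents that add atoms: trimethyl orthoformate, COC(OC)OC; methanol, CO
Why: Acid-catalysed acetalisation driven by the orthoformate as water scavenger, safe for C6 because the neopentyl aldehyde has no α-hydrogen and for the trisubstituted alkene because the acid is mild.

Step 5
Reactants: 6 (4S)-4-(dimethoxymethyl)-4-methyl-1-(propan-2-yl)cyclohex-1-ene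
Product: 9 (5S)-5-(dimethoxymethyl)-5-methyl-2-(propan-2-yl)cyclopent-1-ene-1-carbaldehyde, via secondary ozonide 7 (not isolated), via keto aldehyde 8 (not isolated)
Conditions: O3, CH2Cl2, −78 °C (Sudan Red 7B end point); PPh3, −78 °C → rt; solvent switch; piperidine (0.3 equiv), AcOH (0.3 equiv), toluene, 80 °C
Reagents that add atoms: ozone, [O-][O+]=O
Why: Ozone adds to the only alkene, C1=C9, and the ozonide 7 is reduced by PPh3 to keto aldehyde 8, in which C1 is an aldehyde and C9 an isopropyl ketone; piperidinium acetate then converts the aldehyde alone into its enamine, whose carbon C10 adds to the C9 carbonyl, and loss of water through the iminium ion gives the conjugated enal 9. The closest known reaction type is the ozonolysis of cyclohexenes followed by amine-salt-catalysed aldol condensation of the 6-oxo aldehyde to a 2-alkylcyclopent-1-ene-1-carbaldehyde. The five-membered ring C6–C7–C8–C9–C10 closes by a 5-(enolexo)-exo-trig attack that forms the C9–C10 bond. No stereocentre is created, and the quaternary C6 centre from step 3 cannot epimerise because neither it nor its acetal carbon can enolise. The step needs the aldehyde enamine to react in preference to a ketone enolate, which would join C8 to C1 and give an acylcyclopentene; this is secured by buffered secondary-amine catalysis, under which the unhindered aldehyde condenses with piperidine whereas the α-branched ketone neither forms an enamine nor is deprotonated, and by the fact that dehydration can only occur towards C10.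

Step 6
Reactants: 9 (5S)-5-(dimethoxymethyl)-5-methyl-2-(propan-2-yl)cyclopent-1-ene-1-carbaldehyde
Product: 10 (1R,2S,5R)-2-(dimethoxymethyl)-2-methyl-5-(propan-2-yl)-6-oxabicyclo[3.1.0]hexane-1-carbaldehyde (epoxide oxygen cis to the C6 methyl group)
Conditions: 30% aq. H2O2, NaOH (0.5 equiv), MeOH, 0 °C
Reagents that add atoms: hydrogen peroxide, OO
Why: Weitz–Scheffer nucleophilic epoxidation of an enal, in which hydroperoxide adds reversibly to C9 and the enolate carbon C10 closes on the peroxide oxygen, which should enter on the face of the C6 methyl group, away from the branched dimethoxymethyl group, so that C9 and C10 are set together with the oxygen cis to that methyl group.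

Step 7
Reactants: 10 the epoxy aldehyde
Product: 12 (1R,2R,5S)-5-(dimethoxymethyl)-2-hydroxy-5-methyl-2-(propan-2-yl)cyclopentane-1-carbaldehyde, via C10-epimeric hydroxy aldehyde 11 (not isolated)
Conditions: SmI2 (2.5 equiv), THF/MeOH (4:1), −90 °C; pH 7 buffer; crude in CH2Cl2, DBU (0.2 equiv), 0 °C → rt
Reagents that add atoms: none
Why: Reductive opening of an α,β-epoxy carbonyl compound by SmI2, in which the ketyl cleaves the C10–O bond and leaves the C9 oxygen as the tertiary carbinol cis to the C6 methyl group; protonation of the trivalent samarium enolate at C10 is expected mainly on the face of the alkoxide (giving 11), and because C10 is enolisable the amine base then moves the formyl group to the favoured position trans to both the isopropyl and the dimethoxymethyl group, which is the target arrangement with C10–H trans to C9–OH.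

Step 8
Reactants: 12 the β-hydroxy aldehyde; 13 3-bromo-2-methylprop-1-ene
Product: 14 (1S)-1-[(1S,2R,5S)-5-(dimethoxymethyl)-2-hydroxy-5-methyl-2-(propan-2-yl)cyclopentyl]-3-methylbut-3-en-1-ol
Conditions: In powder (1.5 equiv), THF/H2O (1:1), rt; NaHCO3 work-up
Reagents that add atoms: none
Why: Barbier-type indium-mediated allylation in water, known to run under chelation control with free β-hydroxy aldehydes: trivalent indium bridges the C9 hydroxyl and the aldehyde oxygen in a chelate cis-fused to the cyclopentane, and the methallyl group should add to the exposed Si face of C1 on the side of C10–H, anti to quaternary C6, giving (1S), while the neutral medium avoids retro-aldol cleavage and dehydration of the aldol.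

Step 9
Reactants: 14 the diol; 15 3,4-dimethoxybenzoyl chloride
Product: 16 (1S)-1-[(1S,2R,5S)-5-(dimethoxymethyl)-2-hydroxy-5-methyl-2-(propan-2-yl)cyclopentyl]-3-methylbut-3-en-1-yl 3,4-dimethoxybenzoate
Conditions: Et3N (3 equiv), DMAP (0.5 equiv), CH2Cl2, 0 → 40 °C
Reagents that add atoms: none
Why: DMAP-catalysed acyl transfer to the secondary C1 hydroxyl, selective because the tertiary C9 hydroxyl is too hindered to be acylated, and with retention at C1 because the C–O bond is not touched.

Step 10
Reactants: 16 the veratrate acetal
Product: 17 (1S)-1-[(1S,2R,5S)-5-formyl-2-hydroxy-5-methyl-2-(propan-2-yl)cyclopentyl]-3-methylbut-3-en-1-yl 3,4-dimethoxybenzoate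
Conditions: p-TsOH·H2O (10 mol%), acetone/H2O (10:1), rt
Reagents that add atoms: water, O
Why: Acid-catalysed acetal hydrolysis (transacetalisation to acetone) in a water-rich medium, so that the oxocarbenium ion is trapped by water and not by the alkene; the ester, the tertiary alcohol and the 1,1-disubstituted alkene tolerate the mild acid, the C5 aldehyde has no α-hydrogen, and no lactol can form because C5 is trans to both oxygen functions.

Step 11
Reactants: 17 the aldehyde
Product: 18 (3R,3aS,4S,8aS)-3,8-dihydroxy-8a-methyl-6-methylidene-3-(propan-2-yl)decahydroazulen-4-yl 3,4-dimethoxybenzoate (mixture at C8)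
Conditions: Me2AlCl (3 equiv), CH2Cl2, −78 → 0 °C
Reagents that add atoms: none
Why: Me2AlCl-promoted intramolecular carbonyl-ene reaction of type 2 (tether on the central carbon of the ene), in which the terminal methylene carbon C4 bonds to the aluminium-activated C5 aldehyde while an allylic hydrogen of the methyl group passes to oxygen, closing the seven-membered ring trans-fused to the cyclopentane as the homoallylic alcohol with an exocyclic methylene group; the new C5 carbinol centre may form as a mixture, which is of no consequence because it is oxidised next.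

Step 12
Reactants: 18 the ene adduct
Product: 19 (3R,3aS,4S,8aS)-3-hydroxy-8a-methyl-6-methylidene-8-oxo-3-(propan-2-yl)decahydroazulen-4-yl 3,4-dimethoxybenzoate
Conditions: Dess–Martin periodinane (1.5 equiv), NaHCO3, CH2Cl2, 0 °C → rt
Reagents that add atoms: none
Why: Dess–Martin oxidation of the secondary C5 alcohol to the ketone under buffered neutral conditions that leave the tertiary C9 alcohol, the ester and the alkene untouched.

Step 13
Reactants: 19 the β,γ-unsaturated ketone
Product: 20 (3R,3aS,4S,8aS)-3-hydroxy-6,8a-dimethyl-8-oxo-3-(propan-2-yl)-1,2,3,3a,4,5,8,8a-octahydroazulen-4-yl 3,4-dimethoxybenzoate (CNP0111132.1)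
Conditions: DBU (0.1 equiv), CH2Cl2, 0 °C → rt; AcOH quench as soon as conversion is complete
Reagents that add atoms: none
Why: Base-mediated isomerisation of a β,γ-unsaturated ketone into conjugation through the dienolate formed at the doubly activated C4, which is reprotonated at the exocyclic carbon to give the more stable trisubstituted C3=C4 enone; catalytic base and short exposure keep the C2 hydrogens, and with them the C1 ester, out of play, and no stereocentre is touched.

**Compound list**

1 | 3-methylbutanal | CC(C)CC=O | starting material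
2 | 3-methyl-2-methylidenebutanal (2-isopropylacrolein) | CC(C)C(=C)C=O | intermediate
3 | 2-isopropylbuta-1,3-diene | CC(C)C(=C)C=C | intermediate
4 | methacrolein | C=C(C)C=O | starting material
5 | (1S)-1-methyl-4-(propan-2-yl)cyclohex-3-ene-1-carbaldehyde | O=C[C@@]1(C)CCC(C(C)C)=CC1 | intermediate
6 | (4S)-4-(dimethoxymethyl)-4-methyl-1-(propan-2-yl)cyclohex-1-ene | COC(OC)[C@@]1(C)CCC(C(C)C)=CC1 | intermediate
7 | secondary ozonide of 6 (1,2,4-trioxolane across C1 and C9; mixture at the two new centres) | COC(OC)[C@@]1(C)CCC2(C(C)C)OOC(C1)O2 | intermediate (not isolated)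
8 | (3S)-3-(dimethoxymethyl)-3,7-dimethyl-6-oxooctanal | COC(OC)[C@](C)(CC=O)CCC(=O)C(C)C | intermediate (not isolated)
9 | (5S)-5-(dimethoxymethyl)-5-methyl-2-(propan-2-yl)cyclopent-1-ene-1-carbaldehyde | O=CC1=C(C(C)C)CC[C@]1(C)C(OC)OC | intermediate
10 | (1R,2S,5R)-2-(dimethoxymethyl)-2-methyl-5-(propan-2-yl)-6-oxabicyclo[3.1.0]hexane-1-carbaldehyde (epoxide oxygen cis to the C6 methyl group) | O=C[C@]12O[C@@]1(C(C)C)CC[C@]2(C)C(OC)OC | intermediate
11 | (1S,2R,5S)-5-(dimethoxymethyl)-2-hydroxy-5-methyl-2-(propan-2-yl)cyclopentane-1-carbaldehyde (C10 epimer of 12; formyl cis to isopropyl) | O=C[C@@H]1[C@](O)(C(C)C)CC[C@]1(C)C(OC)OC | intermediate (not isolated)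
12 | (1R,2R,5S)-5-(dimethoxymethyl)-2-hydroxy-5-methyl-2-(propan-2-yl)cyclopentane-1-carbaldehyde (formyl cis to OH and to the ring methyl) | O=C[C@H]1[C@](O)(C(C)C)CC[C@]1(C)C(OC)OC | intermediate
13 | 3-bromo-2-methylprop-1-ene | C=C(C)CBr | starting material
14 | (1S)-1-[(1S,2R,5S)-5-(dimethoxymethyl)-2-hydroxy-5-methyl-2-(propan-2-yl)cyclopentyl]-3-methylbut-3-en-1-ol | C=C(C)C[C@H](O)[C@H]1[C@](O)(C(C)C)CC[C@]1(C)C(OC)OC | intermediate
15 | 3,4-dimethoxybenzoyl chloride | COc1ccc(C(Cl)=O)cc1OC | starting material
16 | (1S)-1-[(1S,2R,5S)-5-(dimethoxymethyl)-2-hydroxy-5-methyl-2-(propan-2-yl)cyclopentyl]-3-methylbut-3-en-1-yl 3,4-dimethoxybenzoate | C=C(C)C[C@H](OC(=O)c1ccc(OC)c(OC)c1)[C@H]2[C@](O)(C(C)C)CC[C@]2(C)C(OC)OC | intermediate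
17 | (1S)-1-[(1S,2R,5S)-5-formyl-2-hydroxy-5-methyl-2-(propan-2-yl)cyclopentyl]-3-methylbut-3-en-1-yl 3,4-dimethoxybenzoate | C=C(C)C[C@H](OC(=O)c1ccc(OC)c(OC)c1)[C@H]2[C@](O)(C(C)C)CC[C@]2(C)C=O | intermediate
18 | (3R,3aS,4S,8aS)-3,8-dihydroxy-8a-methyl-6-methylidene-3-(propan-2-yl)decahydroazulen-4-yl 3,4-dimethoxybenzoate (mixture at C8) | C=C1C[C@H](OC(=O)c2ccc(OC)c(OC)c2)[C@H]3[C@](O)(C(C)C)CC[C@]3(C)C(O)C1 | intermediate
19 | (3R,3aS,4S,8aS)-3-hydroxy-8a-methyl-6-methylidene-8-oxo-3-(propan-2-yl)decahydroazulen-4-yl 3,4-dimethoxybenzoate | C=C1C[C@H](OC(=O)c2ccc(OC)c(OC)c2)[C@H]3[C@](O)(C(C)C)CC[C@]3(C)C(=O)C1 | intermediate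
20 | (3R,3aS,4S,8aS)-3-hydroxy-6,8a-dimethyl-8-oxo-3-(propan-2-yl)-1,2,3,3a,4,5,8,8a-octahydroazulen-4-yl 3,4-dimethoxybenzoate | COc1ccc(C(=O)O[C@H]2CC(C)=CC(=O)[C@@]3(C)CC[C@@](O)(C(C)C)[C@H]23)cc1OC | target

**Step count**

Total: 13 steps. Longest linear sequence: 13 steps, from 3-methylbutanal.

**Steps most likely to fail**

Step 5. The enamine carbon C10 sits next to quaternary C6 and must attack an α-branched ketone, so the closure may be slower than intermolecular self-condensation of the aldehyde. The fallback sets out from keto aldehyde 8, isolated after the PPh3 reduction, and makes the C10 nucleophile regiospecifically as a metal enolate. The aldehyde α-carbon is brominated through its enamine (pyrrolidine cat., N-bromosuccinimide, CH2Cl2, 0 °C) to give (3R)-2-bromo-3-(dimethoxymethyl)-3,7-dimethyl-6-oxooctanal F1. SmI2 (2.2 equiv, THF, −78 °C) then reduces the C10–Br bond to the trivalent samarium aldehyde enolate, which adds to the C9 ketone in a Reformatsky-type aldol closure and gives (5S)-5-(dimethoxymethyl)-2-hydroxy-5-methyl-2-(propan-2-yl)cyclopentane-1-carbaldehyde F2 as a mixture at C9 and C10. Dehydration with Martin sulfurane (Ph2S[OC(CF3)2Ph]2, CH2Cl2, rt), which removes the acidified C10 hydrogen, returns the route at enal 9.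

Step 6. The peroxide may close onto C10 from the face of the dimethoxymethyl group, because a methyl and a secondary acetal differ only moderately in size; the result would be poor facial selectivity. The fallback sets out from enal 9 and uses reagent control. DIBAL-H (CH2Cl2, −78 °C) gives [(5S)-5-(dimethoxymethyl)-5-methyl-2-(propan-2-yl)cyclopent-1-en-1-yl]methanol F3. Sharpless asymmetric epoxidation (Ti(OiPr)4, L-(+)-diethyl tartrate, t-BuOOH, 4 Å sieves, CH2Cl2, −20 °C) delivers oxygen to the face of the C6 methyl group and gives [(1S,2S,5R)-2-(dimethoxymethyl)-2-methyl-5-(propan-2-yl)-6-oxabicyclo[3.1.0]hexan-1-yl]methanol F4. Oxidation (Dess–Martin periodinane, NaHCO3, CH2Cl2) returns the route at epoxy aldehyde 10.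

Step 8. The allylindium reagent may add through a non-chelated transition state, giving poor facial selectivity at C1. The fallback sets out from aldehyde 12 and replaces chelate control by reagent control. Brown methallylboration with (−)-B-methallyldiisopinocampheylborane, made from (+)-α-pinene-derived (−)-Ipc2BOMe and methallylmagnesium chloride (Et2O, −78 °C, then NaOH/H2O2 work-up), uses the antipode that attacks the Si face of aldehydes through a closed chair transition state. It should give diol 14 directly, where the route is rejoined; no new compound is made.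

**Further compounds**

F1 | step 5 | (3R)-2-bromo-3-(dimethoxymethyl)-3,7-dimethyl-6-oxooctanal (mixture at C2; C3 arranged as in 8) | COC(OC)[C@](C)(C(Br)C=O)CCC(=O)C(C)C
F2 | step 5 | (5S)-5-(dimethoxymethyl)-2-hydroxy-5-methyl-2-(propan-2-yl)cyclopentane-1-carbaldehyde (mixture at C1 and C2 of the ring) | O=CC1C(O)(C(C)C)CC[C@]1(C)C(OC)OC
F3 | step 6 | [(5S)-5-(dimethoxymethyl)-5-methyl-2-(propan-2-yl)cyclopent-1-en-1-yl]methanol | OCC1=C(C(C)C)CC[C@]1(C)C(OC)OC
F4 | step 6 | [(1S,2S,5R)-2-(dimethoxymethyl)-2-methyl-5-(propan-2-yl)-6-oxabicyclo[3.1.0]hexan-1-yl]methanol (epoxide oxygen cis to the ring methyl) | OC[C@]12O[C@@]1(C(C)C)CC[C@]2(C)C(OC)OC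
F0 | step 8 | none | none
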